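The target is an ent-labdane: rings A and B, stereocentres C5, C9 and C10 and the exocyclic C8=C17 alkene are disconnected at C4–C5 and C9–C10 to an acyclic all-E C20 tetraenyl diphosphate. One enzymatic proton-triggered bicyclisation closes both rings, sets the three stereocentres in the enantiomeric series and ends with the C8=C17 alkene, leaving an allylic diphosphate. That terminus then serves as a handle: the derived enal is clipped to the C13 methyl ketone, C16 is oxygenated through the kinetic enolate, and C14–C15 are rebuilt as a butenolide whose ring fixes the C13=C14 geometry before amide opening, acylation and adjustment to the acid.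

Key step: step 3

Remark on the structure: labdane numbering is used (C1–C10 decalin, C11–C16 side chain, C17 exocyclic methylene). The SMILES corresponds to 5R,9R,10R (enantiomeric labdane series) with C16 and C15 on the same side of C13=C14 (13Z by the sequence rules); no structure needed correcting.

Remark on the chemistry: moving oxygen to C16 through a deconjugated C15 ester ([2,3] shift of an allyl selenoxide) would erase the C13=C14 geometry and should re-form it with the ester trans to the new C16–O bond, the wrong isomer. The alkene is therefore rebuilt inside a five-membered lactone.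

Assumption: the cyclase is taken to be available by standard heterologous expression in Escherichia coli; it is a catalyst, not a starting material.

Step 1
Reactants: 1 geranylgeraniol ((2E,6E,10E)-3,7,11,15-tetramethylhexadeca-2,6,10,14-tetraen-1-ol)
Product: 2 geranylgeranyl chloride ((2E,6E,10E)-1-chloro-3,7,11,15-tetramethylhexadeca-2,6,10,14-tetraene)
Conditions: N-chlorosuccinimide, Me2S, CH2Cl2, −30 to 0 °C
Reagents that add atoms: N-chlorosuccinimide, O=C1CCC(=O)N1Cl
Why: Corey–Kim-type chlorination in which the alcohol is activated as an alkoxysulfonium ion and displaced by chloride at the primary allylic carbon (SN2), a neutral process that avoids allylic transposition and leaves the alkenes untouched.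

Step 2
Reactants: 2 geranylgeranyl chloride
Product: 3 geranylgeranyl diphosphate (all-E, isolated as its ammonium salt)
Conditions: (Bu4N)3HP2O7, MeCN, 20 °C; sulfonic acid cation-exchange resin (NH4+ form), aq NH4HCO3/iPrOH; lyophilisation
Reagents that add atoms: tris(tetrabutylammonium) hydrogen diphosphate, CCCC[N+](CCCC)(CCCC)CCCC.CCCC[N+](CCCC)(CCCC)CCCC.CCCC[N+](CCCC)(CCCC)CCCC.OP(=O)([O-])OP(=O)([O-])[O-]
Why: SN2 displacement of the primary allylic chloride by the nucleophilic diphosphate trianion in acetonitrile (Davisson–Poulter diphosphorylation), after which cation exchange gives the water-soluble salt needed as enzyme substrate.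

Step 3
Reactants: 3 geranylgeranyl diphosphate
Product: 4 ent-copalyl diphosphate ((13E)-ent-labda-8(17),13-dien-15-yl diphosphate; 5R,9R,10R)
Conditions: recombinant ent-copalyl diphosphate synthase (class 2 diterpene cyclase, e.g. the Arabidopsis thaliana enzyme), MgCl2 (0.1 mM), HEPES buffer pH 7.5, glycerol, dithiothreitol, 30 °C, substrate fed in portions
Reagents that add atoms: none
Why: An active-site aspartic acid protonates C3 of the terminal alkene of 3, which is held chair–chair in the enantiomeric fold; the C4 cation is trapped by the C5=C10 alkene (new bond C4–C5), the C10 cation by the C8=C9 alkene (new bond C9–C10), and the C8 cation then loses a proton from C17. This is the known class 2 diterpene cyclase reaction on its natural substrate, a proton-initiated cation–olefin polyene bicyclisation. Ring A and ring B are each closed in the six-membered endo mode with respect to the attacking alkene. C5, C9 and C10 arise from antiperiplanar addition across the two E alkenes in the chair–chair fold, which gives the trans ring fusion and the equatorial C9 side chain, while the absolute sense (5R,9R,10R) is imposed by the enzyme template because the substrate is achiral. The step needs one enantiomeric fold, termination by loss of a C17 proton only and an intact allylic diphosphate, and these are secured by the shape of the active site, the position of its catalytic base and the absence of a functional diphosphate-ionising (class 1) site, respectively. MgCl2 is kept low and 3 is fed slowly because this synthase is inhibited by excess magnesium and substrate.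

Step 4
Reactants: 4 ent-copalyl diphosphate
Product: 5 ent-copalol ((13E)-ent-labda-8(17),13-dien-15-ol; 5R,9R,10R)
Conditions: calf intestinal alkaline phosphatase, Tris buffer pH 8.5, MgCl2, 37 °C; extraction with hexane
Reagents that add atoms: none
Why: Enzymatic phosphate monoester hydrolysis, which cleaves P–O bonds under mildly basic conditions so that the C15–O bond, the 13E alkene and the acid-sensitive C8=C17 alkene are untouched and no stereocentre is involved.

Step 5
Reactants: 5 ent-copalol
Product: 6 ent-copalal ((13E)-ent-labda-8(17),13-dien-15-al)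
Conditions: MnO2 (activated), hexane, 20 °C
Reagents that add atoms: none
Why: Chemoselective heterogeneous MnO2 oxidation of the allylic alcohol to the conjugated aldehyde, which does not touch the isolated C8=C17 alkene or the ring stereocentres.

Step 6
Reactants: 6 ent-copalal
Product: 8 methyl ketone 14,15-dinor-ent-labd-8(17)-en-13-one, via hydroxy aldehyde 7 (not isolated)
Conditions: K2CO3 (aq), EtOH, reflux, slow N2 stream
Reagents that add atoms: water, O
Why: Base-mediated conjugate hydration followed by retro-aldol cleavage of the β-hydroxy aldehyde (the classical degradation of citral to methylheptenone), which cuts only the conjugated C13=C14 bond because the isolated C8=C17 alkene is inert to hydroxide and C5, C9 and C10 are not enolisable.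

Step 7
Reactants: 8 methyl ketone 14,15-dinor-ent-labd-8(17)-en-13-one
Product: 11 hydroxy ketone 16-hydroxy-14,15-dinor-ent-labd-8(17)-en-13-one, via silyl enol ether 9 (not isolated), via silyloxy ketone 10 (not isolated)
Conditions: LiN(iPr)2, Me3SiCl, THF, −78 °C; solvent exchange; 3-chloroperoxybenzoic acid, NaHCO3, CH2Cl2, −20 °C; citric acid, MeOH, 20 °C
Reagents that add atoms: 3-chloroperoxybenzoic acid, O=C(OO)c1cccc(Cl)c1
Why: Rubottom oxidation, in which kinetic deprotonation by the hindered lithium amide at the methyl group C16 gives the less substituted silyl enol ether, whose electron-rich alkene is epoxidised by the peracid far faster than the 1,1-disubstituted C8=C17 alkene before silyl migration and mild acid release the α-hydroxy ketone.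

Step 8
Reactants: 11 hydroxy ketone 16-hydroxy-14,15-dinor-ent-labd-8(17)-en-13-one
Product: 13 butenolide ent-labda-8(17),13-dien-16,15-olide, via phosphorane ester 12 (not isolated)
Conditions: Ph3P=C=C=O, toluene, 90 °C
Reagents that add atoms: (triphenylphosphoranylidene)ketene, O=C=C=P(c1ccccc1)(c1ccccc1)c1ccccc1
Why: Bestmann butenolide annulation, in which the hydroxyl adds to the ketene ylide to give an ester-stabilised phosphorane that closes by intramolecular Wittig olefination onto the C13 ketone, so that C13=C14 is formed inside the five-membered lactone with C16–O and C15 necessarily cis.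

Step 9
Reactants: 13 butenolide ent-labda-8(17),13-dien-16,15-olide; 14 N,O-dimethylhydroxylamine hydrochloride
Product: 15 (13Z)-16-hydroxy-N-methoxy-N-methyl-ent-labda-8(17),13-dien-15-amide
Conditions: AlMe3, CH2Cl2, 0 to 20 °C; aq KNaC4H4O6 work-up; crude product used at once
Reagents that add atoms: N,O-dimethylhydroxylamine hydrochloride (14), CNOC.Cl
Why: Weinreb aminolysis of a lactone by the aluminium amide formed from AlMe3 and the amine hydrochloride, which attacks the lactone carbonyl in preference to the fully substituted β-carbon C13 and opens the ring with the cis relationship of C16 and C15 (13Z) carried over from the ring.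

Step 10
Reactants: 15 (13Z)-16-hydroxy-N-methoxy-N-methyl-ent-labda-8(17),13-dien-15-amide; 16 isobutyryl chloride
Product: 17 (13Z)-16-(isobutyryloxy)-N-methoxy-N-methyl-ent-labda-8(17),13-dien-15-amide
Conditions: pyridine, 4-(dimethylamino)pyridine (cat.), CH2Cl2, 0 °C
Reagents that add atoms: isobutyryl chloride (16), CC(C)C(Cl)=O
Why: Nucleophile-catalysed O-acylation of the primary allylic alcohol by the acid chloride, carried out at once on the crude hydroxy amide so that relactonisation cannot compete.

Step 11
Reactants: 17 (13Z)-16-(isobutyryloxy)-N-methoxy-N-methyl-ent-labda-8(17),13-dien-15-amide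
Product: 18 (13Z)-16-(isobutyryloxy)-ent-labda-8(17),13-dien-15-al
Conditions: iBu2AlH (1.2 equiv), THF, −78 °C; aq KNaC4H4O6 work-up
Reagents that add atoms: none
Why: Weinreb amide reduction, in which one hydride is delivered to give a chelated tetrahedral aluminium intermediate that is stable at −78 °C and collapses to the aldehyde only on work-up, while the α-branched isobutyrate is reduced much more slowly by iBu2AlH in THF at this temperature.

Step 12
Reactants: 18 (13Z)-16-(isobutyryloxy)-ent-labda-8(17),13-dien-15-al
Product: 19 (13Z)-16-(isobutyryloxy)-ent-labda-8(17),13-dien-15-oic acid (target)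
Conditions: NaClO2, NaH2PO4, 2-methyl-2-butene, t-BuOH/H2O, 0 to 20 °C
Reagents that add atoms: sodium chlorite, [Na+].[O-]Cl=O
Why: Pinnick (Lindgren–Kraus) chlorite oxidation of the enal to the acid under buffered conditions, with 2-methyl-2-butene scavenging hypochlorous acid so that the C8=C17 alkene, the 13Z geometry and the isobutyrate are preserved.

Compound list
1 | geranylgeraniol, (2E,6E,10E)-3,7,11,15-tetramethylhexadeca-2,6,10,14-tetraen-1-ol | CC(C)=CCC/C(C)=C/CC/C(C)=C/CC/C(C)=C/CO | starting material
2 | geranylgeranyl chloride (all-E) | CC(C)=CCC/C(C)=C/CC/C(C)=C/CC/C(C)=C/CCl | intermediate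
3 | geranylgeranyl diphosphate (all-E; handled as ammonium salt) | CC(C)=CCC/C(C)=C/CC/C(C)=C/CC/C(C)=C/COP(=O)(O)OP(=O)(O)O | intermediate
4 | ent-copalyl diphosphate, (13E)-ent-labda-8(17),13-dien-15-yl diphosphate (5R,9R,10R) | C=C1CC[C@@H]2C(C)(C)CCC[C@@]2(C)[C@@H]1CC/C(C)=C/COP(=O)(O)OP(=O)(O)O | intermediate
5 | ent-copalol, (13E)-ent-labda-8(17),13-dien-15-ol | C=C1CC[C@@H]2C(C)(C)CCC[C@@]2(C)[C@@H]1CC/C(C)=C/CO | intermediate
6 | ent-copalal, (13E)-ent-labda-8(17),13-dien-15-al | C=C1CC[C@@H]2C(C)(C)CCC[C@@]2(C)[C@@H]1CC/C(C)=C/C=O | intermediate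
7 | 13-hydroxy-ent-labd-8(17)-en-15-al (both C13 epimers) | C=C1CC[C@@H]2C(C)(C)CCC[C@@]2(C)[C@@H]1CCC(C)(O)CC=O | intermediate (not isolated)
8 | 14,15-dinor-ent-labd-8(17)-en-13-one, 4-[(1R,4aR,8aR)-5,5,8a-trimethyl-2-methylidenedecahydronaphthalen-1-yl]butan-2-one | C=C1CC[C@@H]2C(C)(C)CCC[C@@]2(C)[C@@H]1CCC(C)=O | intermediate
9 | 13-(trimethylsilyloxy)-14,15-dinor-ent-labda-8(17),13(16)-diene | C=C1CC[C@@H]2C(C)(C)CCC[C@@]2(C)[C@@H]1CCC(=C)O[Si](C)(C)C | intermediate (not isolated)
10 | 16-(trimethylsilyloxy)-14,15-dinor-ent-labd-8(17)-en-13-one | C=C1CC[C@@H]2C(C)(C)CCC[C@@]2(C)[C@@H]1CCC(=O)CO[Si](C)(C)C | intermediate (not isolated)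
11 | 16-hydroxy-14,15-dinor-ent-labd-8(17)-en-13-one | C=C1CC[C@@H]2C(C)(C)CCC[C@@]2(C)[C@@H]1CCC(=O)CO | intermediate
12 | 13-oxo-14,15-dinor-ent-labd-8(17)-en-16-yl (triphenylphosphoranylidene)acetate | C=C1CC[C@@H]2C(C)(C)CCC[C@@]2(C)[C@@H]1CCC(=O)COC(=O)C=P(c1ccccc1)(c1ccccc1)c1ccccc1 | intermediate (not isolated)
13 | ent-labda-8(17),13-dien-16,15-olide, 4-{2-[(1R,4aR,8aR)-5,5,8a-trimethyl-2-methylidenedecahydronaphthalen-1-yl]ethyl}furan-2(5H)-one | C=C1CC[C@@H]2C(C)(C)CCC[C@@]2(C)[C@@H]1CCC1=CC(=O)OC1 | intermediate
14 | N,O-dimethylhydroxylamine hydrochloride | CNOC.Cl | starting material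
15 | (13Z)-16-hydroxy-N-methoxy-N-methyl-ent-labda-8(17),13-dien-15-amide | C=C1CC[C@@H]2C(C)(C)CCC[C@@]2(C)[C@@H]1CC/C(CO)=C/C(=O)N(C)OC | intermediate
16 | isobutyryl chloride | CC(C)C(Cl)=O | starting material
17 | (13Z)-16-(isobutyryloxy)-N-methoxy-N-methyl-ent-labda-8(17),13-dien-15-amide | C=C1CC[C@@H]2C(C)(C)CCC[C@@]2(C)[C@@H]1CC/C(COC(=O)C(C)C)=C/C(=O)N(C)OC | intermediate
18 | (13Z)-16-(isobutyryloxy)-ent-labda-8(17),13-dien-15-al | C=C1CC[C@@H]2C(C)(C)CCC[C@@]2(C)[C@@H]1CC/C(COC(=O)C(C)C)=C/C=O | intermediate
19 | (13Z)-16-(isobutyryloxy)-ent-labda-8(17),13-dien-15-oic acid (5R,9R,10R) | C=C1CC[C@@H]2C(C)(C)CCC[C@@]2(C)[C@@H]1CC/C(=C/C(=O)O)COC(=O)C(C)C | target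

Total step count: 12. Longest linear sequence: 12 steps (fully linear from 1).

Steps most likely to fail

Step 6. Conjugate hydration of a lipophilic β,β-disubstituted enal in a two-phase medium may be slow, and the liberated ketone may undergo aldol condensation with acetaldehyde or unreacted enal. Fallback, setting out from 5 and rejoining at 8: the C13=C14 bond is cut oxidatively instead. Hydroxyl-directed epoxidation of 5 (VO(acac)2, t-BuOOH, CH2Cl2, 0 °C), which leaves C8=C17 untouched, should give 13,14-epoxy-ent-labd-8(17)-en-15-ol F1. Payne rearrangement with hydroxide opening (NaOH, t-BuOH/H2O, 70 °C) should give ent-labd-8(17)-ene-13,14,15-triol F2. Glycol cleavage with NaIO4 in aqueous THF at neutral pH should then give the ketone 8.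

Step 11. Chemoselectivity may be lost through hydride attack on the isobutyrate or over-reduction, and the Z enal may isomerise during work-up. Fallback, setting out from 13 and rejoining at 19, avoids all redox changes at C15. The butenolide is saponified with LiOH (one equivalent, THF/H2O) and dried azeotropically to lithium (13Z)-16-hydroxy-ent-labda-8(17),13-dien-15-oate F3. The hydroxyl is deprotonated with LiN(SiMe3)2 in THF at −78 °C to give dilithium (13Z)-16-oxido-ent-labda-8(17),13-dien-15-oate F4. The far more nucleophilic alkoxide is acylated with 16, and acidification to pH 4 at 0 °C should give 19; material that relactonises returns as 13 and is recycled.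

Step 7. The peracid may epoxidise the C8=C17 alkene in competition, and the labile trimethylsilyl enol ether may hydrolyse before it is oxidised. Fallback, setting out from 8 and rejoining at 13, replaces oxygenation and Wittig closure by halogenation, carboxylate displacement and phosphonate olefination. The silyl enol ether 9 is brominated with N-bromosuccinimide (THF, −78 to 0 °C) to 16-bromo-14,15-dinor-ent-labd-8(17)-en-13-one F5. The bromide is displaced by potassium (diethoxyphosphoryl)acetate in DMF to give 13-oxo-14,15-dinor-ent-labd-8(17)-en-16-yl (diethoxyphosphoryl)acetate F6. Intramolecular Horner–Wadsworth–Emmons olefination (LiCl, DBU, MeCN) then closes the butenolide 13.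

Further compounds
F1 | step 6 | 13,14-epoxy-ent-labd-8(17)-en-15-ol (two trans-epoxide diastereomers) | C=C1CC[C@@H]2C(C)(C)CCC[C@@]2(C)[C@@H]1CCC1(C)OC1CO
F2 | step 6 | ent-labd-8(17)-ene-13,14,15-triol (diastereomer mixture) | C=C1CC[C@@H]2C(C)(C)CCC[C@@]2(C)[C@@H]1CCC(C)(O)C(O)CO
F3 | step 11 | lithium (13Z)-16-hydroxy-ent-labda-8(17),13-dien-15-oate | C=C1CC[C@@H]2C(C)(C)CCC[C@@]2(C)[C@@H]1CC/C(CO)=C/C(=O)[O-].[Li+]
F4 | step 11 | dilithium (13Z)-16-oxido-ent-labda-8(17),13-dien-15-oate | C=C1CC[C@@H]2C(C)(C)CCC[C@@]2(C)[C@@H]1CC/C(C[O-])=C/C(=O)[O-].[Li+].[Li+]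
F5 | step 7 | 16-bromo-14,15-dinor-ent-labd-8(17)-en-13-one | C=C1CC[C@@H]2C(C)(C)CCC[C@@]2(C)[C@@H]1CCC(=O)CBr
F6 | step 7 | 13-oxo-14,15-dinor-ent-labd-8(17)-en-16-yl (diethoxyphosphoryl)acetate | C=C1CC[C@@H]2C(C)(C)CCC[C@@]2(C)[C@@H]1CCC(=O)COC(=O)CP(=O)(OCC)OCC
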